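The ratio I watch is nucleophile per electrophile, counted by what one product costs.

| flask | electrophile | nucleophile | solid base | remark | time |
|---|---|---|---|---|---|
| oak | 0.10 M | 0.080 M | 0.030 M | run made earlier |  |
| larch | 0.10 M | 0.15 M | 0.030 M | run made earlier |  |
| north-west | 0.10 M | 0.120 M | 0.0300 M |  | 15 min |
| south-east | 0.10 M | 0.180 M | 0.0300 M |  | 15 min |

| run | time / min | electrophile / % | product / % |
|---|---|---|---|
| oak | 1.00 | 65 | 8 |
| oak | 2.50 | 51 | 19 |
| oak | 5.00 | 43 | 27 |
| oak | 8.00 | 41 | 37 |
| oak | 10.0 | 38 | 38 |
| larch | 0.833 | 62 | 19 |
| larch | 1.50 | 45 | 26 |
| larch | 3.00 | 34 | 41 |
| larch | 6.00 | 26 | 50 |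
| larch | 10.0 | 23 | 62 |

(each reading ± 2 percentage points)

* part of the electrophile that has reacted at the end, north-west
* part of the electrophile that has reacted at the end, south-east
* what raising the concentration of nucleophile from its lowest to its highest value here does to the part of the electrophile that has reacted (changes below 5 percentage points count as none) (it rises / no change / it falls)

- given per volume of solution although it is solid: solid base
- candidate steps: solid base <-> free base; electrophile + nucleophile <-> acid set free + product; acid set free + free base <-> salt of the base; nucleophile + acid set free <-> protonated nucleophile; electrophile <-> dormant form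
- at the start none of the solid base is in solution
- what has gone from electrophile into another species counts as reacted, even if it can come back

I start with the main step by itself. One nucleophile makes one product, so the oak run has room for 80.0%. But it reads 37% at 8.00 min and 38% at 10.0 min, flattening well below that.

Now I add the acid set free. If it ties up a second nucleophile as protonated nucleophile, the ceiling on product, as a share of the electrophile charged, is

f = c(nucleophile) / (2 c(electrophile)).

Oak then gives 40.0%, close to its readings. In this count, where f stays below one, nucleophile is the limiting reagent. Counting the whole solid base as a sparing agent would give 55.0%, further from those readings, so I leave it out.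

Last comes the dormant form. At their last readings, electrophile and product fall short by 24.0% in oak and 15.0% in larch. I read that gap as dormant form. Its ratio to electrophile reads r = 0.632 in oak and 0.652 in larch. What is not product splits by r, so I work with the electrophile left at the ceiling:

left = (1 − f) / (1 + r).

North-west: f = 60.0%, left = 24.5%, reacted 75.5%.

South-east: f = 90.0%, left = 6.13%, reacted 93.9%.

Larch still reads 62% after 10.0 min under its ceiling of 75.0%, so I take the south-east figure as a high estimate of what has reacted. The part reacted rises.

The forecast says 74% (68% to 80%) for north-west, 87% (80% to 93%) for south-east, and it rises. Its grounds: “Each product beyond that point therefore costs two nucleophiles, so more nucleophile pushes conversion further.” My ceiling charges both nucleophiles from the first product.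

North-west gives 72.2% reacted and south-east 84.4%; with more nucleophile it rises, by 12 percentage points. At 15.0 min, north-west holds 0.0499 M of protonated nucleophile against 9.67 × 10⁻⁴ M of salt of the base. My 24.5% stands against 28% of electrophile left there.

    solid base ⇌ free base, rate k1*(cs1 - [free base]) while solid is left; crystals form when [free base] > cs1 (solubility = 0.0970 M, k = 0.00600 s⁻¹)
    electrophile + nucleophile ⇌ acid set free + product (K = 0.570, k = 0.0400 M⁻¹ s⁻¹)
    acid set free + free base ⇌ salt of the base (K = 11.0 M⁻¹, k = 0.550 M⁻¹ s⁻¹)
    nucleophile + acid set free ⇌ protonated nucleophile, settled at all times (K = 1000 M⁻¹)
    electrophile ⇌ dormant form (K = 0.650, k = 0.00720 s⁻¹)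

Take north-west with 0.40 M of electrophile: f = 15.0%, so left = 52.1%. That flask gives 51.0% of electrophile left and 15.9% of product.

The runs were computed for substances that don't exist; scatter was added.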